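## The problem

The target 28 is an achiral bibenzyl. A two-carbon bridge joins ring A, a 3-methoxy-5-hydroxyphenyl ring (A1 carries the bridge, A3 the methoxy group, A5 the hydroxyl), to ring B, a phenol in which B1 carries the bridge, B2 and B6 each carry a 4-hydroxybenzyl group and B3 carries the hydroxyl. There is no stereocentre, so the whole difficulty is positional. Ring B has four contiguous substituents, and B1 is flanked on both sides by benzylic carbons; substitution of a preformed phenol would have to tell B2, B4 and B6 apart. Ring A carries two meta oxygens that differ only by a methyl group, so any route through a 5-substituted resorcinol ends in a statistical monomethylation. The four electron-rich rings and the doubly benzylic methylene groups are sensitive to oxidants, electrophilic halogen and strong acid, so the phenols must travel protected and the diarylmethane bonds must survive the deprotection. The enabling feature is that ring A is the dehydro form of the methyl enol ether of a 5-substituted cyclohexane-1,3-dione. In that dione A3 and A5 are equivalent through a mirror plane containing A1 and A4, so mono-etherification can give only one compound, and the dione is the Michael–Claisen product of a methyl enone (A1, A4, A5, A6) and a malonate (A2, A3).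

## Retrosynthesis

28 is traced to the tris(benzyl ether) 27 by cutting three O–CH2Ph bonds. Benzyl is preferred to methyl, which could not be told from the A3 methoxy group, and to silyl, which would not survive hot alkoxide and hydroxide. The forward step is one hydrogenolysis that must leave the diarylmethane and bibenzyl C–C bonds alone.

27 is traced to the vinylogous ester 24 by removing the aromatic unsaturation of ring A (dehydrogenation across A6–A1, then tautomerisation), and 24 to dione 23 by cutting the O–CH3 bond. The neighbouring order, aromatising first to a resorcinol and methylating afterwards, would give mono-, di- and unmethylated material. In the chosen order the mirror symmetry of 23 allows only one mono enol ether. The forward dehydrogenation must start from the kinetic enolate at A6.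

23 is cut at A1–A2 and A3–A4 into enone 18 and dimethyl malonate 19. This removes ring A altogether and leaves a linear enone, against cross-coupling of a preformed, desymmetrised ring A unit, which would bring back the monomethylation problem. The forward reaction is a malonate conjugate addition, a six-membered Claisen closure and a decarboxylation.

18 is cut at its C=C bond into aldehyde 16 and the stabilised ylide 17, which fixes the E geometry. 16 comes from dioxolane 15 by hydrolysis, and 15 from phenol 14 by O-benzylation, so the B3 oxygen carries the same protecting group as the other two phenols.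

14 is traced to cyclohexenone 11 by removing the aromaticity of ring B. In 11 the carbonyl carbon becomes B3, C2 is B2, C3 is B1 and C4 is B6, so the contiguous substitution pattern is set on an enone, where each position has its own reactivity, and not on an arene. The forward step is a dehydrogenation through the kinetic enolate at C6 of 11.

11 is cut at the B1–CH2 bond into the vinylogous ester 7 and bromide 8, used as its Grignard reagent 9. Carbonyl addition with alkylative transposition puts the three-carbon chain on the carbon between the two benzyl groups, a position that electrophilic chemistry on a phenol could not reach. The forward step needs 1,2-addition to a hindered ketone and an acidic transposition that spares the dioxolane.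

7 is cut at the B6–CH2 bond into vinylogous ester 5 and the commercial bromide 6 (kinetic alkylation at C6). 5 comes from dione 4 by cutting the O–ethyl bond, and 4 is cut at the B2–CH2 bond into cyclohexane-1,3-dione 1 and aldehyde 2 (reductive alkylation at the only doubly activated carbon). The two benzyl groups are thus installed by two different, position-specific reactions.

## Roads not taken

Alternative 1: Ring B would be cut across B1–B6 and B2–B3 into 6-[4-(benzyloxy)benzyl]-3-hydroxy-2H-pyran-2-one A2 (B3 to B6) and ynone A3 (B1 and B2, with the bridge and ring A attached). With a tertiary amine the oxidopyrone adds across the triple bond, and the bridged lactone undergoes decarboxylative retro-cycloaddition to give 2-hydroxybenzophenone A1. Reduction of the diaryl ketone to the methylene group and debenzylation would finish the synthesis.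
- Merits: ring B is assembled with all four substituents in one step, the regiochemistry follows from the polarity of both partners, and the route is convergent.
- Weak points: A2 is not a simple commercial pyrone and needs its own synthesis. An internal ynone with an alkyl group on the attacked carbon is a slow partner for this cycloaddition. Ring A must be bought or made as a desymmetrised 3-benzyloxy-5-methoxy arene, which is the monomethylation problem moved upstream.
- Comparison: in convergence and in step count after the key step this road is better than the chosen plan, which is fully linear. The chosen plan sets against it that every building block is a simple commercial compound, that each step is a classical reaction, and that the ring A oxygens are differentiated by symmetry.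

Alternative 2: Both ring B–CH2 bonds would be cut, leading back to bromophenol A5 and two equivalents of 4-(hydroxymethyl)phenol A6. Heated with carbonate base in water, A6 gives the quinone methide A7, which alkylates the phenolate of A5 at the free ortho and para positions to give A4. The bromine blocks the second ortho position and would be removed with the benzyl ether at the end.
- Merits: it mirrors the likely biogenesis, needs no protection of the incoming phenols, and is by far the shortest road.
- Weak points: both positions to be alkylated flank the bridge, and the ortho position lies between the hydroxyl and the bridge. The newly attached hydroxybenzyl rings are themselves phenolates and react with A7, and A6 self-condenses, so stopping at exactly two benzyl groups in the right places is not controlled. Ring A again has to arrive desymmetrised.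
- Comparison: on step economy this road clearly wins. The chosen plan sets against it positional certainty, since each benzyl group is placed at a defined carbon by dione or enolate chemistry and over-benzylation cannot occur.

Alternative 3: The B2–CH2 bond and the B1–bridge bond would be cut, giving aryl iodide A9, benzylic chloride A10 and styrene A11. Under palladium/norbornene relay catalysis (Pd(OAc)2, tri(2-furyl)phosphine, Cs2CO3) the ortho C–H bond of A9 would be benzylated and the ipso position closed by a Heck reaction to give stilbene A8. One hydrogenation would then saturate the alkene and remove the benzyl ethers.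
- Merits: three components are joined in one step and the end game is a single operation.
- Weak points: the C–H bond to be functionalised lies between the iodide and a benzyloxy group, so the palladacycle of divalent palladium must form at a flanked position and leads to four contiguous substituents. Benzylic chlorides also add directly to zerovalent palladium and can divert the relay. A9 needs a regiodefined synthesis, and A11 is once more a desymmetrised ring A.
- Comparison: it is shorter and more modular than the chosen plan. The chosen plan sets against it a lower methodological risk at the most congested bond, and ring A built with its oxygens already differentiated.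

Key step: step 9

Remark: 28 has no stereocentre. The sp3 stereocentres of 7, 10 to 13, 20 to 22, 24 and 25 arise without control and are erased by aromatisation or decarboxylation, so these compounds are written without configuration (racemates or diastereomer mixtures).

## Route

Step 1
Reactants: 1 cyclohexane-1,3-dione; 2 4-(benzyloxy)benzaldehyde
Product: 4 2-[4-(benzyloxy)benzyl]cyclohexane-1,3-dione, via 2-arylidene dione 3 (not isolated)
Conditions: Hantzsch ester (diethyl 2,6-dimethyl-1,4-dihydropyridine-3,5-dicarboxylate, 1 equiv), L-proline (cat.), CH2Cl2, rt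
Reagents that add atoms: none
Why: Organocatalytic three-component reductive alkylation: Knoevenagel condensation at the doubly activated C2 gives 3, which is reduced at once by hydride transfer from the Hantzsch ester, so a second dione cannot add to it.

Step 2
Reactants: 4 2-[4-(benzyloxy)benzyl]cyclohexane-1,3-dione
Product: 5 2-[4-(benzyloxy)benzyl]-3-ethoxycyclohex-2-en-1-one
Conditions: EtOH, TsOH·H2O (cat.), toluene, reflux, Dean–Stark
Reagents that add atoms: ethanol, CCO
Why: Acid-catalysed enol etherification of a 1,3-dione with azeotropic removal of water; the dione is symmetric, so only one vinylogous ester can form.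

Step 3
Reactants: 5 2-[4-(benzyloxy)benzyl]-3-ethoxycyclohex-2-en-1-one; 6 1-(benzyloxy)-4-(bromomethyl)benzene
Product: 7 2,6-bis[4-(benzyloxy)benzyl]-3-ethoxycyclohex-2-en-1-one (racemic)
Conditions: LiN(i-Pr)2, THF, −78 °C; then 6, −78 to 0 °C
Reagents that add atoms: none
Why: Kinetic deprotonation of a vinylogous ester occurs at C6 (Stork–Danheiser alkylation) and the lithium enolate is C-alkylated by the reactive benzylic bromide; the new stereocentre is uncontrolled and is erased in step 5.

Step 4
Reactants: 7 2,6-bis[4-(benzyloxy)benzyl]-3-ethoxycyclohex-2-en-1-one; 8 2-(2-bromoethyl)-1,3-dioxolane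
Product: 11 2,4-bis[4-(benzyloxy)benzyl]-3-[2-(1,3-dioxolan-2-yl)ethyl]cyclohex-2-en-1-one (racemic), via [2-(1,3-dioxolan-2-yl)ethyl]magnesium bromide 9 (not isolated), via tertiary allylic alcohol 10 (not isolated)
Conditions: 8, Mg, THF, 25 °C; then 7, THF, 0 °C to rt; then 1 M aq. HCl, 0 °C, short contact
Reagents that add atoms: water, O
Why: Stork–Danheiser transposition: 1,2-addition of the Grignard reagent gives 10, which ionises in cold dilute acid to an ethoxy-stabilised allyl cation that is hydrolysed to the transposed enone. The dioxolane should survive because this ionisation is far faster than acetal hydrolysis.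

Step 5
Reactants: 11 2,4-bis[4-(benzyloxy)benzyl]-3-[2-(1,3-dioxolan-2-yl)ethyl]cyclohex-2-en-1-one
Product: 14 2,4-bis[4-(benzyloxy)benzyl]-3-[2-(1,3-dioxolan-2-yl)ethyl]phenol, via 6-(phenylselanyl) enone 12 (not isolated), via cross-conjugated dienone 13 (not isolated)
Conditions: LiN(i-Pr)2, THF, −78 °C; PhSeBr, −78 °C; then pyridine, 30% aq. H2O2, 0 °C to rt
Reagents that add atoms: none
Why: Kinetic selenenylation at C6 followed by oxidation to the selenoxide and syn elimination gives dienone 13, whose sp3 C4–H is lost on tautomerisation to the phenol; the buffered, non-acidic medium spares the dioxolane and the benzyl ethers.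

Step 6
Reactants: 14 2,4-bis[4-(benzyloxy)benzyl]-3-[2-(1,3-dioxolan-2-yl)ethyl]phenol
Product: 15 2-(2-{3-(benzyloxy)-2,6-bis[4-(benzyloxy)benzyl]phenyl}ethyl)-1,3-dioxolane
Conditions: BnBr, K2CO3, DMF, rt to 50 °C
Reagents that add atoms: benzyl bromide, BrCc1ccccc1
Why: Williamson etherification of the phenolate; the acetal is inert to base, and the B3 oxygen now carries the same protecting group as the other two phenols.

Step 7
Reactants: 15 2-(2-{3-(benzyloxy)-2,6-bis[4-(benzyloxy)benzyl]phenyl}ethyl)-1,3-dioxolane
Product: 16 3-{3-(benzyloxy)-2,6-bis[4-(benzyloxy)benzyl]phenyl}propanal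
Conditions: 2 M aq. HCl, THF, rt
Reagents that add atoms: water, O
Why: Acid hydrolysis of a dioxolane to the aldehyde; aryl benzyl ethers are stable to dilute aqueous acid at room temperature.

Step 8
Reactants: 16 3-{3-(benzyloxy)-2,6-bis[4-(benzyloxy)benzyl]phenyl}propanal; 17 1-(triphenylphosphoranylidene)propan-2-one
Product: 18 (3E)-6-{3-(benzyloxy)-2,6-bis[4-(benzyloxy)benzyl]phenyl}hex-3-en-2-one
Conditions: CH2Cl2, rt to 40 °C
Reagents that add atoms: none
Why: Wittig reaction of an unhindered aliphatic aldehyde with a stabilised ylide, which gives the E-enone under thermodynamic control of the oxaphosphetane.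

Step 9
Reactants: 18 (3E)-6-{3-(benzyloxy)-2,6-bis[4-(benzyloxy)benzyl]phenyl}hex-3-en-2-one; 19 dimethyl malonate
Product: 23 5-(2-{3-(benzyloxy)-2,6-bis[4-(benzyloxy)benzyl]phenyl}ethyl)cyclohexane-1,3-dione, via Michael adduct 20 (not isolated), via cyclic keto ester 21 (not isolated), via keto acid 22 (not isolated)
Conditions: NaOCH3 (1.2 equiv), CH3OH/THF, reflux; then 2 M aq. NaOH, reflux; then aq. HCl to pH 2, 70 °C
Reagents that add atoms: none
Why: Methoxide deprotonates 19 and the soft malonate anion adds 1,4 to enone 18, forming A1–A2 in Michael adduct 20. Proton transfer gives the methyl ketone enolate, which attacks one malonate ester carbonyl in a 6-(enolexo)-exo-trig Claisen (Dieckmann-type) closure that forms A3–A4 and expels methoxide. The closure is driven by deprotonation of the acidic cyclic β-dicarbonyl system of 21, so the reversible Michael step and any double-bond migration in 18 are funnelled to one product. Hydroxide then saponifies the remaining ester, and acidification releases keto acid 22, which loses CO2 through the usual six-membered transition state on warming to give 23. The closest known reaction type is the classical malonate Michael–Claisen synthesis of 5-alkylcyclohexane-1,3-diones from alk-3-en-2-ones, as in the preparation of dimedone from mesityl oxide. No stereocentre remains: those of 20 to 22 vanish on decarboxylation, and A1 of 23 lies on a mirror plane. The step needs 1,4- over 1,2-addition, secured by the stabilised nucleophile and the unhindered enone, and closure through the methyl group only, secured because closure through the internal methylene would give a four-membered ring. The aryl benzyl ethers are inert to alkoxide, hydroxide and brief warm dilute acid.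

Step 10
Reactants: 23 5-(2-{3-(benzyloxy)-2,6-bis[4-(benzyloxy)benzyl]phenyl}ethyl)cyclohexane-1,3-dione
Product: 24 5-(2-{3-(benzyloxy)-2,6-bis[4-(benzyloxy)benzyl]phenyl}ethyl)-3-methoxycyclohex-2-en-1-one (racemic)
Conditions: CH3OH/toluene, TsOH·H2O (cat.), 60 °C
Reagents that add atoms: methanol, CO
Why: Acid-catalysed enol etherification of a 1,3-dione; the two carbonyl groups of 23 are mirror images of each other, so one constitution results (as a racemate), and its stereocentre at A1 is erased in step 11.

Step 11
Reactants: 24 5-(2-{3-(benzyloxy)-2,6-bis[4-(benzyloxy)benzyl]phenyl}ethyl)-3-methoxycyclohex-2-en-1-one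
Product: 27 3-(2-{3-(benzyloxy)-2,6-bis[4-(benzyloxy)benzyl]phenyl}ethyl)-5-methoxyphenol, via 6-(phenylselanyl) enone 25 (not isolated), via cross-conjugated dienone 26 (not isolated)
Conditions: LiN(i-Pr)2, THF, −78 °C; PhSeBr, −78 °C; then pyridine, 30% aq. H2O2, 0 °C to rt
Reagents that add atoms: none
Why: The kinetic enolate of the vinylogous ester forms at A6 and is selenenylated anti to the A1 substituent, which places selenium syn to the A1 hydrogen. Selenoxide syn elimination can then only run towards A1, and dienone 26 tautomerises to the 3-methoxyphenol, a known way from 3-alkoxycyclohexenones to resorcinol monoethers.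

Step 12
Reactants: 27 3-(2-{3-(benzyloxy)-2,6-bis[4-(benzyloxy)benzyl]phenyl}ethyl)-5-methoxyphenol
Product: 28 3-[2-(3-hydroxy-5-methoxyphenyl)ethyl]-2,4-bis(4-hydroxybenzyl)phenol
Conditions: H2 (1 atm), 10% Pd/C, EtOAc/CH3OH, rt
Reagents that add atoms: none
Why: Hydrogenolysis of three aryl benzyl ethers; the diarylmethane and bibenzyl C–C bonds and the methyl ether are not cleaved under these conditions.

## Compound list

1 | cyclohexane-1,3-dione | O=C1CCCC(=O)C1 | starting material
2 | 4-(benzyloxy)benzaldehyde | O=Cc1ccc(OCc2ccccc2)cc1 | starting material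
3 | 2-[4-(benzyloxy)benzylidene]cyclohexane-1,3-dione | O=C1CCCC(=O)C1=Cc1ccc(OCc2ccccc2)cc1 | intermediate
4 | 2-[4-(benzyloxy)benzyl]cyclohexane-1,3-dione | O=C1CCCC(=O)C1Cc1ccc(OCc2ccccc2)cc1 | intermediate
5 | 2-[4-(benzyloxy)benzyl]-3-ethoxycyclohex-2-en-1-one | CCOC1=C(Cc2ccc(OCc3ccccc3)cc2)C(=O)CCC1 | intermediate
6 | 1-(benzyloxy)-4-(bromomethyl)benzene | BrCc1ccc(OCc2ccccc2)cc1 | starting material
7 | 2,6-bis[4-(benzyloxy)benzyl]-3-ethoxycyclohex-2-en-1-one (racemic) | CCOC1=C(Cc2ccc(OCc3ccccc3)cc2)C(=O)C(Cc2ccc(OCc3ccccc3)cc2)CC1 | intermediate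
8 | 2-(2-bromoethyl)-1,3-dioxolane | BrCCC1OCCO1 | starting material
9 | [2-(1,3-dioxolan-2-yl)ethyl]magnesium bromide | Br[Mg]CCC1OCCO1 | intermediate
10 | 2,6-bis[4-(benzyloxy)benzyl]-1-[2-(1,3-dioxolan-2-yl)ethyl]-3-ethoxycyclohex-2-en-1-ol (diastereomer mixture) | CCOC1=C(Cc2ccc(OCc3ccccc3)cc2)C(O)(CCC2OCCO2)C(Cc2ccc(OCc3ccccc3)cc2)CC1 | intermediate
11 | 2,4-bis[4-(benzyloxy)benzyl]-3-[2-(1,3-dioxolan-2-yl)ethyl]cyclohex-2-en-1-one (racemic) | O=C1CCC(Cc2ccc(OCc3ccccc3)cc2)C(CCC2OCCO2)=C1Cc1ccc(OCc2ccccc2)cc1 | intermediate
12 | 2,4-bis[4-(benzyloxy)benzyl]-3-[2-(1,3-dioxolan-2-yl)ethyl]-6-(phenylselanyl)cyclohex-2-en-1-one (diastereomer mixture) | O=C1C([Se]c2ccccc2)CC(Cc2ccc(OCc3ccccc3)cc2)C(CCC2OCCO2)=C1Cc1ccc(OCc2ccccc2)cc1 | intermediate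
13 | 2,4-bis[4-(benzyloxy)benzyl]-3-[2-(1,3-dioxolan-2-yl)ethyl]cyclohexa-2,5-dien-1-one (racemic) | O=C1C=CC(Cc2ccc(OCc3ccccc3)cc2)C(CCC2OCCO2)=C1Cc1ccc(OCc2ccccc2)cc1 | intermediate
14 | 2,4-bis[4-(benzyloxy)benzyl]-3-[2-(1,3-dioxolan-2-yl)ethyl]phenol | Oc1ccc(Cc2ccc(OCc3ccccc3)cc2)c(CCC2OCCO2)c1Cc1ccc(OCc2ccccc2)cc1 | intermediate
15 | 2-(2-{3-(benzyloxy)-2,6-bis[4-(benzyloxy)benzyl]phenyl}ethyl)-1,3-dioxolane | c1ccc(COc2ccc(Cc3ccc(OCc4ccccc4)cc3)c(CCC3OCCO3)c2Cc2ccc(OCc3ccccc3)cc2)cc1 | intermediate
16 | 3-{3-(benzyloxy)-2,6-bis[4-(benzyloxy)benzyl]phenyl}propanal | O=CCCc1c(Cc2ccc(OCc3ccccc3)cc2)ccc(OCc2ccccc2)c1Cc1ccc(OCc2ccccc2)cc1 | intermediate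
17 | 1-(triphenylphosphoranylidene)propan-2-one | CC(=O)C=P(c1ccccc1)(c1ccccc1)c1ccccc1 | starting material
18 | (3E)-6-{3-(benzyloxy)-2,6-bis[4-(benzyloxy)benzyl]phenyl}hex-3-en-2-one | CC(=O)/C=C/CCc1c(Cc2ccc(OCc3ccccc3)cc2)ccc(OCc2ccccc2)c1Cc1ccc(OCc2ccccc2)cc1 | intermediate
19 | dimethyl malonate | COC(=O)CC(=O)OC | starting material
20 | dimethyl 2-(1-{3-(benzyloxy)-2,6-bis[4-(benzyloxy)benzyl]phenyl}-5-oxohexan-3-yl)propanedioate (racemic) | COC(=O)C(C(=O)OC)C(CCc1c(Cc2ccc(OCc3ccccc3)cc2)ccc(OCc2ccccc2)c1Cc1ccc(OCc2ccccc2)cc1)CC(C)=O | intermediate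
21 | methyl 2-(2-{3-(benzyloxy)-2,6-bis[4-(benzyloxy)benzyl]phenyl}ethyl)-4,6-dioxocyclohexane-1-carboxylate (diastereomer mixture, present as its enolate) | COC(=O)C1C(=O)CC(=O)CC1CCc1c(Cc2ccc(OCc3ccccc3)cc2)ccc(OCc2ccccc2)c1Cc1ccc(OCc2ccccc2)cc1 | intermediate
22 | 2-(2-{3-(benzyloxy)-2,6-bis[4-(benzyloxy)benzyl]phenyl}ethyl)-4,6-dioxocyclohexane-1-carboxylic acid (diastereomer mixture) | OC(=O)C1C(=O)CC(=O)CC1CCc1c(Cc2ccc(OCc3ccccc3)cc2)ccc(OCc2ccccc2)c1Cc1ccc(OCc2ccccc2)cc1 | intermediate
23 | 5-(2-{3-(benzyloxy)-2,6-bis[4-(benzyloxy)benzyl]phenyl}ethyl)cyclohexane-1,3-dione | O=C1CC(=O)CC(CCc2c(Cc3ccc(OCc4ccccc4)cc3)ccc(OCc3ccccc3)c2Cc2ccc(OCc3ccccc3)cc2)C1 | intermediate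
24 | 5-(2-{3-(benzyloxy)-2,6-bis[4-(benzyloxy)benzyl]phenyl}ethyl)-3-methoxycyclohex-2-en-1-one (racemic) | COC1=CC(=O)CC(CCc2c(Cc3ccc(OCc4ccccc4)cc3)ccc(OCc3ccccc3)c2Cc2ccc(OCc3ccccc3)cc2)C1 | intermediate
25 | 5-(2-{3-(benzyloxy)-2,6-bis[4-(benzyloxy)benzyl]phenyl}ethyl)-3-methoxy-6-(phenylselanyl)cyclohex-2-en-1-one (diastereomer mixture) | COC1=CC(=O)C([Se]c2ccccc2)C(CCc2c(Cc3ccc(OCc4ccccc4)cc3)ccc(OCc3ccccc3)c2Cc2ccc(OCc3ccccc3)cc2)C1 | intermediate
26 | 3-(2-{3-(benzyloxy)-2,6-bis[4-(benzyloxy)benzyl]phenyl}ethyl)-5-methoxycyclohexa-2,5-dien-1-one | COC1=CC(=O)C=C(CCc2c(Cc3ccc(OCc4ccccc4)cc3)ccc(OCc3ccccc3)c2Cc2ccc(OCc3ccccc3)cc2)C1 | intermediate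
27 | 3-(2-{3-(benzyloxy)-2,6-bis[4-(benzyloxy)benzyl]phenyl}ethyl)-5-methoxyphenol | COc1cc(O)cc(CCc2c(Cc3ccc(OCc4ccccc4)cc3)ccc(OCc3ccccc3)c2Cc2ccc(OCc3ccccc3)cc2)c1 | intermediate
28 | 3-[2-(3-hydroxy-5-methoxyphenyl)ethyl]-2,4-bis(4-hydroxybenzyl)phenol | COc1cc(O)cc(CCc2c(Cc3ccc(O)cc3)ccc(O)c2Cc2ccc(O)cc2)c1 | target

## Step count and uncertain steps

Total: 12 steps. Longest linear sequence: 12 steps (1 to 28).

Step 9 (key step). What may go wrong: incomplete Claisen closure with retro-Michael return to 18, base-induced double-bond migration or self-condensation of 18 before the malonate adds, and slow reaction because the lipophilic substrate dissolves poorly in methanol. Fallback: exchange donor and acceptor. Setting out from aldehyde 16, a Horner–Wadsworth–Emmons reaction with trimethyl phosphonoacetate (NaH, THF) would give methyl (2E)-5-{3-(benzyloxy)-2,6-bis[4-(benzyloxy)benzyl]phenyl}pent-2-enoate F1. Methyl acetoacetate and NaOCH3 in CH3OH/THF would add to F1 to give dimethyl 2-acetyl-3-(2-{3-(benzyloxy)-2,6-bis[4-(benzyloxy)benzyl]phenyl}ethyl)pentanedioate F2. The acetyl methyl group of F2 closes onto the distal ester and gives the same cyclic keto ester 21, where the route is rejoined; saponification and decarboxylation lead to 23 as in step 9.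

Step 4. What may go wrong: enolisation of the hindered ketone 7 at C6 by the Grignard reagent in place of addition, and partial opening of the dioxolane during the acidic transposition. Fallback: remove the enolisable hydrogen and reach the arene oxidation level by isomerisation. Setting out from 5, its lithium enolate would be added to aldehyde 2 to give 2-[4-(benzyloxy)benzyl]-6-{[4-(benzyloxy)phenyl](hydroxy)methyl}-3-ethoxycyclohex-2-en-1-one F3. Mesylation and elimination (CH3SO2Cl, Et3N, then DBU) would give (6E)-2-[4-(benzyloxy)benzyl]-6-[4-(benzyloxy)benzylidene]-3-ethoxycyclohex-2-en-1-one F4, which has no hydrogen at C6. Addition of Grignard reagent 9 and cold dilute acid would give (4E)-2-[4-(benzyloxy)benzyl]-4-[4-(benzyloxy)benzylidene]-3-[2-(1,3-dioxolan-2-yl)ethyl]cyclohex-2-en-1-one F5, an isomer of 14. DBU would convert F5 into 14 by proton shifts; the route is rejoined at 14 and step 5 is no longer needed.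

Step 5. What may go wrong: competing deprotonation of 11 at the γ positions, and over-oxidation or ring selenenylation of the newly formed phenol by the selenium by-products in the presence of peroxide. Fallback: from 11, the kinetic enolate would be trapped (LiN(i-Pr)2, Me3SiCl) as ({4,6-bis[4-(benzyloxy)benzyl]-5-[2-(1,3-dioxolan-2-yl)ethyl]cyclohexa-1,5-dien-1-yl}oxy)(trimethyl)silane F6. Dehydrosilylation with Pd(OAc)2 in CH3CN (Saegusa–Ito oxidation) would give dienone 13, which tautomerises to 14 with neither peroxide nor electrophilic selenium present.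

Step 11. What may go wrong: the product is a resorcinol monoether, the most electron-rich ring of the route, so electrophilic selenenylation or oxidation of the product may compete. Selenenylation syn to the A1 substituent would also leave no syn hydrogen for the elimination. Fallback: an oxidant-free sulfoxide elimination. From 24, LiN(i-Pr)2 (2 equiv) and methyl benzenesulfinate would give 5-(2-{3-(benzyloxy)-2,6-bis[4-(benzyloxy)benzyl]phenyl}ethyl)-3-methoxy-6-(phenylsulfinyl)cyclohex-2-en-1-one F7, whose acidic α-hydrogen lets the diastereomers interconvert. Heating in toluene over CaCO3 would eliminate the sulfenic acid to give dienone 26 and, after tautomerisation, 27.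

## Further compounds

F1 | step 9 | methyl (2E)-5-{3-(benzyloxy)-2,6-bis[4-(benzyloxy)benzyl]phenyl}pent-2-enoate | COC(=O)/C=C/CCc1c(Cc2ccc(OCc3ccccc3)cc2)ccc(OCc2ccccc2)c1Cc1ccc(OCc2ccccc2)cc1
F2 | step 9 | dimethyl 2-acetyl-3-(2-{3-(benzyloxy)-2,6-bis[4-(benzyloxy)benzyl]phenyl}ethyl)pentanedioate | COC(=O)CC(CCc1c(Cc2ccc(OCc3ccccc3)cc2)ccc(OCc2ccccc2)c1Cc1ccc(OCc2ccccc2)cc1)C(C(C)=O)C(=O)OC
F3 | step 4 | 2-[4-(benzyloxy)benzyl]-6-{[4-(benzyloxy)phenyl](hydroxy)methyl}-3-ethoxycyclohex-2-en-1-one | CCOC1=C(Cc2ccc(OCc3ccccc3)cc2)C(=O)C(C(O)c2ccc(OCc3ccccc3)cc2)CC1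
F4 | step 4 | (6E)-2-[4-(benzyloxy)benzyl]-6-[4-(benzyloxy)benzylidene]-3-ethoxycyclohex-2-en-1-one | CCOC1=C(Cc2ccc(OCc3ccccc3)cc2)C(=O)/C(=C/c2ccc(OCc3ccccc3)cc2)CC1
F5 | step 4 | (4E)-2-[4-(benzyloxy)benzyl]-4-[4-(benzyloxy)benzylidene]-3-[2-(1,3-dioxolan-2-yl)ethyl]cyclohex-2-en-1-one | O=C1CC/C(=C\c2ccc(OCc3ccccc3)cc2)C(CCC2OCCO2)=C1Cc1ccc(OCc2ccccc2)cc1
F6 | step 5 | ({4,6-bis[4-(benzyloxy)benzyl]-5-[2-(1,3-dioxolan-2-yl)ethyl]cyclohexa-1,5-dien-1-yl}oxy)(trimethyl)silane | C[Si](C)(C)OC1=CCC(Cc2ccc(OCc3ccccc3)cc2)C(CCC2OCCO2)=C1Cc1ccc(OCc2ccccc2)cc1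
F7 | step 11 | 5-(2-{3-(benzyloxy)-2,6-bis[4-(benzyloxy)benzyl]phenyl}ethyl)-3-methoxy-6-(phenylsulfinyl)cyclohex-2-en-1-one | COC1=CC(=O)C(S(=O)c2ccccc2)C(CCc2c(Cc3ccc(OCc4ccccc4)cc3)ccc(OCc3ccccc3)c2Cc2ccc(OCc3ccccc3)cc2)C1
A1 | alternative 1 | [4-(benzyloxy)phenyl](3-[4-(benzyloxy)benzyl]-2-{2-[3-(benzyloxy)-5-methoxyphenyl]ethyl}-6-hydroxyphenyl)methanone | COc1cc(OCc2ccccc2)cc(CCc2c(Cc3ccc(OCc4ccccc4)cc3)ccc(O)c2C(=O)c2ccc(OCc3ccccc3)cc2)c1
A2 | alternative 1 | 6-[4-(benzyloxy)benzyl]-3-hydroxy-2H-pyran-2-one | O=c1oc(Cc2ccc(OCc3ccccc3)cc2)ccc1O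
A3 | alternative 1 | 1-[4-(benzyloxy)phenyl]-5-[3-(benzyloxy)-5-methoxyphenyl]pent-2-yn-1-one | COc1cc(OCc2ccccc2)cc(CCC#CC(=O)c2ccc(OCc3ccccc3)cc2)c1
A4 | alternative 2 | 3-{2-[3-(benzyloxy)-5-methoxyphenyl]ethyl}-6-bromo-2,4-bis(4-hydroxybenzyl)phenol | COc1cc(OCc2ccccc2)cc(CCc2c(Cc3ccc(O)cc3)cc(Br)c(O)c2Cc2ccc(O)cc2)c1
A5 | alternative 2 | 5-{2-[3-(benzyloxy)-5-methoxyphenyl]ethyl}-2-bromophenol | COc1cc(OCc2ccccc2)cc(CCc2ccc(Br)c(O)c2)c1
A6 | alternative 2 | 4-(hydroxymethyl)phenol | OCc1ccc(O)cc1
A7 | alternative 2 | 4-methylidenecyclohexa-2,5-dien-1-one | C=C1C=CC(=O)C=C1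
A8 | alternative 3 | 1-(benzyloxy)-3-[(E)-2-{3-(benzyloxy)-2,6-bis[4-(benzyloxy)benzyl]phenyl}ethenyl]-5-methoxybenzene | COc1cc(OCc2ccccc2)cc(/C=C/c2c(Cc3ccc(OCc4ccccc4)cc3)ccc(OCc3ccccc3)c2Cc2ccc(OCc3ccccc3)cc2)c1
A9 | alternative 3 | 4-(benzyloxy)-1-[4-(benzyloxy)benzyl]-2-iodobenzene | Ic1cc(OCc2ccccc2)ccc1Cc1ccc(OCc2ccccc2)cc1
A10 | alternative 3 | 1-(benzyloxy)-4-(chloromethyl)benzene | ClCc1ccc(OCc2ccccc2)cc1
A11 | alternative 3 | 1-(benzyloxy)-3-ethenyl-5-methoxybenzene | C=Cc1cc(OC)cc(OCc2ccccc2)c1
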